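**Retrosynthetic overview**

1. Numbering (germacrane): ring C1–C10 with C1/C2 epoxide, C3 ketone, Z-C4=C5, C6–O (lactone), C8 ester, C10 carbinol; lactone carbons C11–C13. The oxirane is added last by nucleophilic epoxidation of the E-C1=C2 enone of the ring dienone.
2. Enabling feature: in that dienone the C3 carbonyl lies between two vinylic ring carbons (C2 and C4), so C3 can be delivered as CO. A carbonylative Stille macrocyclisation of a C4 vinyl iodide onto a C2 vinylstannane forms C3–C4 and then closes the ten-membered ring at C2–C3.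
3. The open precursor is cut at C7–C8: zinc Barbier union of a 3-(bromomethyl)butenolide (C4–C7, C11–C13, C15) with a β-hydroxy aldehyde (C1, C2, C8–C10, C14), then Mitsunobu inversion at C8 to install the isobutyrate.
4. Ring order: butenolide (metathesis), then α-methylene lactone (Barbier), then ten-membered carbocycle (key step), then oxirane.
5. Stereocentres: C6 from a Sharpless kinetic resolution, C10 from a Sharpless epoxidation, C7 and C8 relayed from C6, C1/C2 from the macrocycle and the C10 hydroxyl.

Key step: step 12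

**Route**

Step 1
Reactants: 1 acrolein; 2 1-propynylmagnesium bromide
Product: 3 rac-hex-1-en-4-yn-3-ol
Conditions: THF, −78 → 0 °C; aq NH4Cl
Reagents that add atoms: none
Why: Grignard 1,2-addition of the alkynyl reagent to the enal carbonyl at low temperature should give the racemic vinyl propynyl carbinol.

Step 2
Reactants: 3 rac-hex-1-en-4-yn-3-ol
Product: 4 (3S)-hex-1-en-4-yn-3-ol (recovered enantiomer)
Conditions: Ti(OiPr)4 (0.2 equiv), L-(+)-diisopropyl tartrate (0.25 equiv), t-BuOOH (0.6 equiv), 4 Å MS, CH2Cl2, −20 °C; chromatography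
Reagents that add atoms: none
Why: Sharpless kinetic resolution: with L-(+)-tartrate the (R)-alcohol should be epoxidised fast at its vinyl group, leaving the (S)-alcohol that becomes C6.

Step 3
Reactants: 4 (3S)-hex-1-en-4-yn-3-ol
Product: 5 (3S,4Z)-5-iodohexa-1,4-dien-3-ol
Conditions: NaAlH2(OCH2CH2OMe)2, THF, 0 °C → rt; then I2, −78 → 0 °C
Reagents that add atoms: iodine, [I][I]
Why: Hydroxyl-directed trans-hydroalumination of the propargylic alcohol puts aluminium on the distal carbon, and iodinolysis with retention should give the Z-iodoalkene with iodine cis to the carbinol carbon, as the Z-C4=C5 bond requires.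

Step 4
Reactants: 5 (3S,4Z)-5-iodohexa-1,4-dien-3-ol; 6 2-(bromomethyl)acrylic acid
Product: 8 (3S,4Z)-5-iodohexa-1,4-dien-3-yl 2-(bromomethyl)prop-2-enoate, via 2-(bromomethyl)acryloyl chloride 7 (not isolated)
Conditions: 6, (COCl)2, DMF (cat.), CH2Cl2, 0 °C → rt, evaporate; then 5, iPr2NEt, CH2Cl2, −40 → 0 °C
Reagents that add atoms: oxalyl chloride, O=C(Cl)C(=O)Cl (its chlorine is in intermediate 7 only)
Why: Acylation of the secondary alcohol by the acid chloride made in situ; the hindered amine and low temperature should limit attack on the allylic bromide.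

Step 5
Reactants: 8 (3S,4Z)-5-iodohexa-1,4-dien-3-yl 2-(bromomethyl)prop-2-enoate
Product: 9 (5S)-3-(bromomethyl)-5-[(1Z)-2-iodoprop-1-en-1-yl]furan-2(5H)-one
Conditions: second-generation Grubbs catalyst (5 mol %), toluene (0.01 M), 80 °C
Reagents that add atoms: none
Why: Ring-closing metathesis of the vinyl group with the 1,1-disubstituted acrylate should close the butenolide, while the trisubstituted iodoalkene is too hindered to take part.

Step 6
Reactants: 10 (2E)-3-methylpent-2-en-4-yn-1-ol
Product: 11 [(2S,3S)-3-ethynyl-3-methyloxiran-2-yl]methanol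
Conditions: Ti(OiPr)4 (10 mol %), L-(+)-diethyl tartrate (12 mol %), t-BuOOH, 4 Å MS, CH2Cl2, −20 °C
Reagents that add atoms: tert-butyl hydroperoxide, CC(C)(C)OO
Why: Sharpless asymmetric epoxidation: L-(+)-tartrate should deliver oxygen to the alkene face that gives the (2S,3S)-epoxide, which fixes the later C10 centre.

Step 7
Reactants: 11 [(2S,3S)-3-ethynyl-3-methyloxiran-2-yl]methanol
Product: 12 (3R)-3-methylpent-4-yne-1,3-diol
Conditions: NaAlH2(OCH2CH2OMe)2, THF, −20 → 0 °C
Reagents that add atoms: none
Why: Hydroxyl-directed reductive opening of the 2,3-epoxy alcohol: hydride is delivered intramolecularly to C2, away from the fully substituted C3, so the tertiary C–O bond and its configuration are kept; low temperature should spare the alkyne.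

Step 8
Reactants: 12 (3R)-3-methylpent-4-yne-1,3-diol
Product: 13 (3R,4E)-3-methyl-5-(tributylstannyl)pent-4-ene-1,3-diol
Conditions: Bu3SnH, PdCl2(PPh3)2 (2 mol %), THF, 0 °C
Reagents that add atoms: tributyltin hydride, CCCC[SnH](CCCC)CCCC
Why: Palladium-catalysed syn-hydrostannation of the terminal alkyne; the fully substituted propargylic carbon should steer tin to the terminal carbon and give the E-vinylstannane.

Step 9
Reactants: 13 (3R,4E)-3-methyl-5-(tributylstannyl)pent-4-ene-1,3-diol
Product: 14 (3R,4E)-3-hydroxy-3-methyl-5-(tributylstannyl)pent-4-enal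
Conditions: Dess–Martin periodinane, NaHCO3, CH2Cl2, 0 °C; used crude
Reagents that add atoms: none
Why: Dess–Martin oxidation takes only the primary alcohol to the aldehyde, since the tertiary alcohol cannot be oxidised, and the buffered conditions should spare the vinylstannane and the β-hydroxy aldehyde.

Step 10
Reactants: 9 (5S)-3-(bromomethyl)-5-[(1Z)-2-iodoprop-1-en-1-yl]furan-2(5H)-one; 14 (3R,4E)-3-hydroxy-3-methyl-5-(tributylstannyl)pent-4-enal
Product: 15 (4R,5S)-4-[(1S,3R,4E)-1,3-dihydroxy-3-methyl-5-(tributylstannyl)pent-4-en-1-yl]-5-[(1Z)-2-iodoprop-1-en-1-yl]-3-methylidenedihydrofuran-2(3H)-one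
Conditions: Zn dust, THF/sat. aq NH4Cl, 0 °C → rt
Reagents that add atoms: none
Why: Zinc Barbier allylation through a chair (Zimmerman–Traxler) transition state: the allylzinc from 9 attacks with its ring γ-carbon (C7) anti to the C6 substituent, giving the trans C6/C7 lactone and the exocyclic methylene, while the ring-fixed E-type allyl geometry should place the C8 hydroxyl as the (8S)-epimer, opposite to the target at C8.

Step 11
Reactants: 15 (the 8S alcohol)
Product: 16 (1R,3R,4E)-3-hydroxy-1-{(2S,3R)-2-[(1Z)-2-iodoprop-1-en-1-yl]-4-methylidene-5-oxooxolan-3-yl}-3-methyl-5-(tributylstannyl)pent-4-en-1-yl 2-methylpropanoate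
Conditions: PPh3, diisopropyl azodicarboxylate, isobutyric acid, toluene, 0 °C → rt
Reagents that add atoms: isobutyric acid, CC(C)C(=O)O
Why: Mitsunobu esterification with SN2 inversion at C8 should turn the (8S)-alcohol into the (8R)-isobutyrate in one operation; the tertiary C10 alcohol is not activated.

Step 12
Reactants: 16 (vinyl iodide/vinylstannane seco ester)
Product: 18 tagitinin C, (1E,4Z,6R,7R,8R,10R)-10-hydroxy-3-oxogermacra-1,4,11(13)-trien-6,12-olid-8-yl 2-methylpropanoate, via C3-acylpalladium iodide 17 (not isolated)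
Conditions: Pd2(dba)3 (10 mol %), AsPh3 (40 mol %), CO (3 atm), NMP/THF, 55 °C, 16 added by syringe pump (final 0.002 M)
Reagents that add atoms: carbon monoxide, [C-]#[O+]
Why: Zerovalent palladium inserts into the C4–I bond with retention of the Z geometry, CO insertion gives the C3 acylpalladium iodide 17, and transmetalation of the C2 vinylstannane followed by reductive elimination forms the ring-closing C2–C3 bond, so CO becomes the C3 ketone. The closest known reaction type is the intramolecular carbonylative Stille coupling of a vinyl halide or triflate with a vinylstannane to a macrocyclic cross-conjugated dienone. The ten-membered carbocycle is closed in the endo mode by acyl–vinyl reductive elimination, from a chain held in a turn by the Z-C4=C5 alkene and the trans-fused lactone at C6/C7. No stereocentre is formed; the Z-C4=C5 and E-C1=C2 geometries are carried over from the iodide and the stannane. The step needs CO insertion to outrun direct vinyl–vinyl coupling and ring closure to outrun oligomerisation: the direct coupling would have to form a more strained nine-membered diene, CO pressure favours the acyl complex, and slow addition at high dilution favours cyclisation, while the α-methylene lactone, the isobutyrate and the free tertiary alcohol should be inert under these neutral conditions.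

Step 13
Reactants: 18 tagitinin C
Product: 19 target, 1β,2α-epoxytagitinin C, (1R,2R,4Z,6R,7R,8R,10R)-1,2-epoxy-10-hydroxy-3-oxogermacra-4,11(13)-dien-6,12-olid-8-yl 2-methylpropanoate
Conditions: t-BuOOH (1.2 equiv), DBU (0.2 equiv), CH2Cl2, 0 °C
Reagents that add atoms: tert-butyl hydroperoxide, CC(C)(C)OO
Why: Weitz–Scheffer nucleophilic epoxidation: the peroxide anion should add to C1 of the less substituted E-enone on the outer ring face flanked by the C10 hydroxyl (hydrogen-bond delivery), and the enolate then closes to the trans-(1R,2R)-oxirane, while the α-methylated C4=C5 enone and the ester-type α-methylene lactone should react more slowly.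

**Compound list**

1 | acrolein | C=CC=O | starting material
2 | 1-propynylmagnesium bromide | CC#C[Mg]Br | starting material
3 | rac-hex-1-en-4-yn-3-ol | C=CC(O)C#CC | intermediate
4 | (3S)-hex-1-en-4-yn-3-ol | C=C[C@H](O)C#CC | intermediate
5 | (3S,4Z)-5-iodohexa-1,4-dien-3-ol | C=C[C@H](O)/C=C(/C)I | intermediate
6 | 2-(bromomethyl)acrylic acid | C=C(CBr)C(=O)O | starting material
7 | 2-(bromomethyl)acryloyl chloride | C=C(CBr)C(=O)Cl | intermediate (not isolated)
8 | (3S,4Z)-5-iodohexa-1,4-dien-3-yl 2-(bromomethyl)prop-2-enoate | C=C[C@H](OC(=O)C(=C)CBr)/C=C(/C)I | intermediate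
9 | (5S)-3-(bromomethyl)-5-[(1Z)-2-iodoprop-1-en-1-yl]furan-2(5H)-one | O=C1O[C@H](/C=C(/C)I)C=C1CBr | intermediate
10 | (2E)-3-methylpent-2-en-4-yn-1-ol | C#C/C(C)=C/CO | starting material
11 | [(2S,3S)-3-ethynyl-3-methyloxiran-2-yl]methanol | C#C[C@]1(C)O[C@H]1CO | intermediate
12 | (3R)-3-methylpent-4-yne-1,3-diol | C#C[C@](C)(O)CCO | intermediate
13 | (3R,4E)-3-methyl-5-(tributylstannyl)pent-4-ene-1,3-diol | CCCC[Sn](CCCC)(CCCC)/C=C/[C@](C)(O)CCO | intermediate
14 | (3R,4E)-3-hydroxy-3-methyl-5-(tributylstannyl)pent-4-enal | CCCC[Sn](CCCC)(CCCC)/C=C/[C@](C)(O)CC=O | intermediate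
15 | (4R,5S)-4-[(1S,3R,4E)-1,3-dihydroxy-3-methyl-5-(tributylstannyl)pent-4-en-1-yl]-5-[(1Z)-2-iodoprop-1-en-1-yl]-3-methylidenedihydrofuran-2(3H)-one | C=C1C(=O)O[C@H](/C=C(/C)I)[C@H]1[C@H](C[C@@](C)(O)/C=C/[Sn](CCCC)(CCCC)CCCC)O | intermediate
16 | (1R,3R,4E)-3-hydroxy-1-{(2S,3R)-2-[(1Z)-2-iodoprop-1-en-1-yl]-4-methylidene-5-oxooxolan-3-yl}-3-methyl-5-(tributylstannyl)pent-4-en-1-yl 2-methylpropanoate | C=C1C(=O)O[C@H](/C=C(/C)I)[C@H]1[C@@H](C[C@@](C)(O)/C=C/[Sn](CCCC)(CCCC)CCCC)OC(=O)C(C)C | intermediate
17 | C3-acylpalladium iodide formed from 16 and CO (AsPh3 ligands on palladium not drawn) | C=C1C(=O)O[C@H](/C=C(/C)C(=O)[Pd]I)[C@H]1[C@@H](C[C@@](C)(O)/C=C/[Sn](CCCC)(CCCC)CCCC)OC(=O)C(C)C | intermediate (not isolated)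
18 | tagitinin C, (1E,4Z,6R,7R,8R,10R)-10-hydroxy-3-oxogermacra-1,4,11(13)-trien-6,12-olid-8-yl 2-methylpropanoate | C=C1C(=O)O[C@@H]2/C=C(/C)C(=O)/C=C/[C@](C)(O)C[C@@H](OC(=O)C(C)C)[C@@H]12 | intermediate
19 | 1β,2α-epoxytagitinin C (CNP0273626.1) | C=C1C(=O)O[C@@H]2/C=C(/C)C(=O)[C@@H]3O[C@H]3[C@](C)(O)C[C@@H](OC(=O)C(C)C)[C@@H]12 | target

**Step count and risks**

Total steps: 13. Longest linear sequence: 9 steps (steps 1–5, then 10–13).

Steps most likely to fail:

Step 12. Ring closure of the acylpalladium intermediate may lose to intermolecular coupling (oligomerisation), to protodestannylation, or to capture of the acyl complex by the exocyclic methylene. The fallback sets out from 16 and comes back at 18, forming the same C2–C3 bond by carbonyl addition instead of cross-coupling. 16 would be formylated at C4 (Pd(PPh3)4, CO, Bu3SnH added slowly, THF, 50 °C) to the Z-enal with the stannane retained, F1. Iododestannylation (I2, CH2Cl2, 0 °C) would give the E-vinyl iodide enal F2. Nozaki–Hiyama–Kishi macrocyclisation (CrCl2, NiCl2 cat., DMSO/THF, high dilution) would close the ring to the C3 carbinol F3, as both C3 epimers. Oxidation (MnO2 or Dess–Martin periodinane, CH2Cl2) would then give 18.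

Step 13. The peroxide may add unselectively among the three Michael acceptors, or to the wrong face of C1=C2. The fallback sets out from 18 and comes back at 19, moving the epoxidation to the allylic alcohol oxidation level, where it is electrophilic and hydroxyl-directed. Luche reduction of 18 (NaBH4, CeCl3·7H2O, MeOH, −78 °C) would give the C3 carbinol F3. VO(acac)2/t-BuOOH (CH2Cl2, 0 °C) should epoxidise C1=C2, the alkene flanked by both the C3 and C10 hydroxyls, to the epoxy alcohol F4, leaving the electron-poor methylene lactone untouched. Dess–Martin oxidation of the C3 carbinol would then give 19.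

Step 11. Activation of the hindered C8 carbinol may lead to elimination toward C7, oxetane formation with the C10 hydroxyl, or translactonisation instead of SN2 inversion. The fallback sets out from 15 and comes back at 16, setting C8 by directed reduction. Dess–Martin oxidation of 15 (NaHCO3, CH2Cl2, 0 °C) would give the β-hydroxy ketone F5. Evans–Saksena reduction (Me4NBH(OAc)3, MeCN/AcOH, −30 °C), with hydride delivered from the C10 hydroxyl, should give the 8,10-anti diol F6 with the (8R) configuration. Selective acylation of the secondary alcohol (isobutyric anhydride, DMAP cat., pyridine, 0 °C) would then give 16.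

Further compounds
F1 | step 12 | C4-formyl analogue of 16 (Z-enal in place of the vinyl iodide, stannane kept) | C=C1C(=O)O[C@H](/C=C(/C)C=O)[C@H]1[C@@H](C[C@@](C)(O)/C=C/[Sn](CCCC)(CCCC)CCCC)OC(=O)C(C)C
F2 | step 12 | C4-formyl, C2-iodo analogue of 16 (E-vinyl iodide in place of the stannane) | C=C1C(=O)O[C@H](/C=C(/C)C=O)[C@H]1[C@@H](C[C@@](C)(O)/C=C/I)OC(=O)C(C)C
F3 | step 12 | 3-deoxo-3-hydroxy analogue of 18 (C3 carbinol, both C3 epimers) | C=C1C(=O)O[C@@H]2/C=C(/C)C(O)/C=C/[C@](C)(O)C[C@@H](OC(=O)C(C)C)[C@@H]12
F4 | step 13 | 3-deoxo-3-hydroxy analogue of 19 ((1R,2S)-epoxy C3 carbinol, both C3 epimers) | C=C1C(=O)O[C@@H]2/C=C(/C)C(O)[C@@H]3O[C@H]3[C@](C)(O)C[C@@H](OC(=O)C(C)C)[C@@H]12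
F5 | step 11 | 8-oxo analogue of 15 (β-hydroxy ketone) | C=C1C(=O)O[C@H](/C=C(/C)I)[C@H]1C(=O)C[C@@](C)(O)/C=C/[Sn](CCCC)(CCCC)CCCC
F6 | step 11 | (8R)-epimer of 15 (8,10-anti diol) | C=C1C(=O)O[C@H](/C=C(/C)I)[C@H]1[C@@H](C[C@@](C)(O)/C=C/[Sn](CCCC)(CCCC)CCCC)O
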